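**Retrosynthetic overview**
- Ring B (pyran) is closed last: the C1 hydroxyl displaces benzylamine at C3 of a vinylogous amide, and C8a is set by equilibration.
- Ring A (carbocycle) is made first, in the light-driven key step: a secondary enaminone (N on C3) adds [2+2] to a tethered allene, and retro-Mannich opening inserts C4a–C4 between C5 and C3.
- The enaminone comes from an ynone, assembled from the side-chain enyne acetylide (C5, C3, C1′–C7′) and a lactic-acid-derived dioxolanone acyl donor (C6–C8a, C1, C4a, C4).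
- Stereocentres: C7 from D-lactic acid (self-regeneration), C8 by chair aldol with an achiral allenal; C4′/C5′ from L-isoleucine, C3′ by chelation-controlled alkynylation; E-olefin by trans-hydroalumination.

Assumption: the 8a configuration of the target (H-8/H-8a trans, C1 trans to the C8 hydroxyl) is the thermodynamically preferred one at this enolisable position; core atoms are numbered C1, O2, C3, C4, C4a, C5–C8, C8a and side-chain atoms C1′–C7′.

**Route**

Step 1
Reactants: 1 L-isoleucine [(2S,3S)-2-amino-3-methylpentanoic acid]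
Product: 2 (2S,3S)-2-hydroxy-3-methylpentanoic acid
Conditions: NaNO2, 1 M H2SO4, H2O, 0 °C → rt
Reagents that add atoms: water, O
Why: Diazotisation of the α-amino acid with carboxylate participation (double inversion) replaces NH2 by OH with net retention, so both isoleucine stereocentres (future C4′ and C5′) are carried over.

Step 2
Reactants: 2 (2S,3S)-2-hydroxy-3-methylpentanoic acid
Product: 3 (3S,4S)-3-hydroxy-4-methylhexan-2-one
Conditions: MeLi (3.5 equiv), THF, 0 °C → rt; inverse quench into 1 M HCl, 0 °C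
Reagents that add atoms: methyllithium, [Li]C
Why: Organolithium ketone synthesis from a lithium carboxylate, in which the gem-dialkoxide collapses to the methyl ketone only on acidic quench and the α- and β-stereocentres are not touched.

Step 3
Reactants: 3 (3S,4S)-3-hydroxy-4-methylhexan-2-one
Product: 4 (5S,6S,7S)-5,7-dimethyl-1-(trimethylsilyl)nona-1,3-diyne-5,6-diol
Conditions: Me3SiC≡C–C≡CSiMe3 + MeLi·LiBr (THF, 0 °C) → LiC≡C–C≡CSiMe3 (2.3 equiv); MgBr2·OEt2; then 3, THF, −78 → −20 °C; aqueous NH4Cl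
Reagents that add atoms: 1,4-bis(trimethylsilyl)buta-1,3-diyne (used as its monolithio derivative), C[Si](C)(C)C#CC#C[Si](C)(C)C
Why: Cram-chelate (cyclic model) controlled acetylide addition to the metal-alkoxide-chelated α-hydroxy ketone from the face of the small H substituent sets the tertiary carbinol C3′ as S.

Step 4
Reactants: 4 (5S,6S,7S)-5,7-dimethyl-1-(trimethylsilyl)nona-1,3-diyne-5,6-diol
Product: 6 (3E,5S,6S,7S)-5,7-dimethylnon-3-en-1-yne-5,6-diol, via TMS-enyne diol 5 (not isolated)
Conditions: LiAlH4, THF, 0 °C → rt; H2O/15% NaOH work-up; then K2CO3 (cat.), MeOH, rt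
Reagents that add atoms: none
Why: Alkoxide-directed trans-hydroalumination (LiAlH4 reduction of a propargylic alcohol) reduces only the triple bond next to the carbinol to the E-olefin, and base-mediated protodesilylation then frees the terminal alkyne.

Step 5
Reactants: 6 (3E,5S,6S,7S)-5,7-dimethylnon-3-en-1-yne-5,6-diol
Product: 7 (3E,5S,6S,7S)-5,7-dimethyl-5,6-bis(triethylsilyloxy)non-3-en-1-yne
Conditions: Et3SiOSO2CF3 (2.5 equiv), 2,6-lutidine, CH2Cl2, −78 → 0 °C
Reagents that add atoms: triethylsilyl trifluoromethanesulfonate, CC[Si](CC)(CC)OS(=O)(=O)C(F)(F)F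
Why: Silyl triflate silylation protects the secondary and the hindered tertiary hydroxyl so that the alkyne C–H is the only acidic site in the coupling step.

Step 6
Reactants: 8 4-chlorobut-2-yn-1-ol
Product: 9 tert-butyl[(4-chlorobut-2-yn-1-yl)oxy]dimethylsilane
Conditions: tBuMe2SiCl, imidazole, DMF, 0 °C → rt
Reagents that add atoms: tert-butyldimethylsilyl chloride, CC(C)(C)[Si](C)(C)Cl
Why: Imidazole-promoted silylation of the primary alcohol masks the future C1 oxygen until the last step.

Step 7
Reactants: 9 tert-butyl[(4-chlorobut-2-yn-1-yl)oxy]dimethylsilane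
Product: 10 2-[(tert-butyldimethylsilyloxy)methyl]buta-2,3-dien-1-ol
Conditions: In powder, NaI, 37% aqueous HCHO, THF/H2O, rt
Reagents that add atoms: formaldehyde, C=O
Why: Indium Barbier reaction in which the γ-substituted propargylindium attacks formaldehyde by SE2′ at the substituted alkyne carbon, giving the 1,1-disubstituted allene that carries C8a, C1, C4a and C4 without any stereocentre.

Step 8
Reactants: 10 2-[(tert-butyldimethylsilyloxy)methyl]buta-2,3-dien-1-ol
Product: 11 2-[(tert-butyldimethylsilyloxy)methyl]buta-2,3-dienal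
Conditions: MnO2 (activated), CH2Cl2, rt; used at once
Reagents that add atoms: none
Why: MnO2 oxidation of the activated (allenylic) primary alcohol gives the aldehyde without touching the allene or the silyl ether.

Step 9
Reactants: 12 D-lactic acid [(R)-2-hydroxypropanoic acid]; 13 pivalaldehyde
Product: 14 (2R,5R)-2-tert-butyl-5-methyl-1,3-dioxolan-4-one
Conditions: TsOH·H2O (cat.), H2SO4 (cat.), pentane, reflux (Dean–Stark); recrystallise (pentane, −78 °C)
Reagents that add atoms: none
Why: Acid-catalysed acetalisation (self-regeneration of stereocentres) relays the lactic acid centre to the acetal carbon, the favoured cis isomer being purified by crystallisation.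

Step 10
Reactants: 14 (2R,5R)-2-tert-butyl-5-methyl-1,3-dioxolan-4-one; 11 2-[(tert-butyldimethylsilyloxy)methyl]buta-2,3-dienal
Product: 17 (2R,5S)-2-tert-butyl-5-[(1S)-2-[(tert-butyldimethylsilyloxy)methyl]-1-(triethylsilyloxy)buta-2,3-dien-1-yl]-5-methyl-1,3-dioxolan-4-one, via lithium enolate 15 (not isolated), via lithium aldolate 16 (not isolated)
Conditions: LiN(iPr)2, THF, −78 °C; 11, −78 °C; Et3SiOSO2CF3, −78 → −40 °C
Reagents that add atoms: triethylsilyl trifluoromethanesulfonate, CC[Si](CC)(CC)OS(=O)(=O)C(F)(F)F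
Why: Aldol addition of the ring-locked Z(O)-enolate anti to the tert-butyl group sets C7 as S, a Zimmerman–Traxler chair with the allenyl group equatorial (methyl and new oxygen syn) sets C8 as S, and the aldolate is trapped as its silyl ether.

Step 11
Reactants: 7 (3E,5S,6S,7S)-5,7-dimethyl-5,6-bis(triethylsilyloxy)non-3-en-1-yne; 17 (2R,5S)-2-tert-butyl-5-[(1S)-2-[(tert-butyldimethylsilyloxy)methyl]-1-(triethylsilyloxy)buta-2,3-dien-1-yl]-5-methyl-1,3-dioxolan-4-one
Product: 19 (4S,5S,9E,11S,12S,13S)-3-[(tert-butyldimethylsilyloxy)methyl]-5-hydroxy-5,11,13-trimethyl-4,11,12-tris(triethylsilyloxy)pentadeca-1,2,9-trien-7-yn-6-one, via lithium acetylide 18 (not isolated)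
Conditions: 7, n-BuLi, THF, −78 °C; BF3·OEt2; 17, −78 → −40 °C; aqueous NH4Cl at −78 °C
Reagents that add atoms: none
Why: Acetylide acylation (ynone synthesis) in which the BF3-activated acylal-type carbonyl gives a tetrahedral adduct that survives until work-up and then collapses with loss of pivalaldehyde to the ynone and the free C7 tertiary alcohol.

Step 12
Reactants: 19 (4S,5S,9E,11S,12S,13S)-3-[(tert-butyldimethylsilyloxy)methyl]-5-hydroxy-5,11,13-trimethyl-4,11,12-tris(triethylsilyloxy)pentadeca-1,2,9-trien-7-yn-6-one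
Product: 22 (5S,6S)-3-[(3E,5S,6S,7S)-2-(benzylamino)-5,7-dimethyl-5,6-bis(triethylsilyloxy)nona-1,3-dien-1-yl]-4-[(tert-butyldimethylsilyloxy)methyl]-6-hydroxy-6-methyl-5-(triethylsilyloxy)cyclohex-2-en-1-one (both C4 epimers), via Z-enaminone 20 (not isolated), via cyclobutane photoadduct 21 (not isolated)
Conditions: BnNH2 (1.1 equiv), MeCN, 0 °C; degas, dilute to 5 mM; hν (365 nm LED), −40 °C; then dark, rt
Reagents that add atoms: benzylamine, NCc1ccccc1
Why: Proposed new method: conjugate addition of benzylamine places nitrogen on C3 by construction and gives the N–H···O chelated enaminone, whose excited state bonds through its α-carbon C5 to the central carbon of the acyl-tethered allene (six-membered closure, allyl/α-amino-allyl 1,4-biradical) and closes at the CH2 terminus to a methylenecyclobutane, after which the push–pull C3–C5 bond breaks by retro-Mannich fragmentation on warming so that C4a–C5 and C3–C4 are formed, ring A is closed and no new stereocentre has to be controlled (C8a is set later); the closest known reaction type is the vinylogous-amide [2+2] photocycloaddition/retro-Mannich sequence (aza variant of the de Mayo reaction), shown for alkenes but not for an allene tethered through the acyl side of an acyclic enaminone.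

Step 13
Reactants: 22 (5S,6S)-3-[(3E,5S,6S,7S)-2-(benzylamino)-5,7-dimethyl-5,6-bis(triethylsilyloxy)nona-1,3-dien-1-yl]-4-[(tert-butyldimethylsilyloxy)methyl]-6-hydroxy-6-methyl-5-(triethylsilyloxy)cyclohex-2-en-1-one
Product: 24 (7S,8S,8aS)-3-[(1E,3S,4S,5S)-3,4-dihydroxy-3,5-dimethylhept-1-en-1-yl]-7,8-dihydroxy-7-methyl-1,7,8,8a-tetrahydro-6H-isochromen-6-one, via desilylated aminodienone 23 (not isolated)
Conditions: HF (48% aqueous), MeCN/H2O, 0 °C → rt; then NaHCO3 to pH 7–8, rt, 2 h
Reagents that add atoms: none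
Why: Acidic fluoride desilylation frees all hydroxyls, the C1 hydroxyl then displaces benzylamine at C3 by addition–elimination on the protonated vinylogous amide (cyclocondensation to the six-membered enol ether, ring B), and C8a, the γ-position of the dienone, equilibrates by enolisation to the epimer with C1 trans to the C8 hydroxyl under control of C7 and C8.

**Compound list**

1 | L-isoleucine, (2S,3S)-2-amino-3-methylpentanoic acid | CC[C@H](C)[C@H](N)C(=O)O | starting material
2 | (2S,3S)-2-hydroxy-3-methylpentanoic acid | CC[C@H](C)[C@H](O)C(=O)O | intermediate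
3 | (3S,4S)-3-hydroxy-4-methylhexan-2-one | CC[C@H](C)[C@H](O)C(C)=O | intermediate
4 | (5S,6S,7S)-5,7-dimethyl-1-(trimethylsilyl)nona-1,3-diyne-5,6-diol | CC[C@H](C)[C@H](O)[C@@](C)(O)C#CC#C[Si](C)(C)C | intermediate
5 | (3E,5S,6S,7S)-5,7-dimethyl-1-(trimethylsilyl)non-3-en-1-yne-5,6-diol (TMS-enyne diol, not isolated) | CC[C@H](C)[C@H](O)[C@@](C)(O)/C=C/C#C[Si](C)(C)C | intermediate
6 | (3E,5S,6S,7S)-5,7-dimethylnon-3-en-1-yne-5,6-diol | CC[C@H](C)[C@H](O)[C@@](C)(O)/C=C/C#C | intermediate
7 | (3E,5S,6S,7S)-5,7-dimethyl-5,6-bis(triethylsilyloxy)non-3-en-1-yne | CC[C@H](C)[C@H](O[Si](CC)(CC)CC)[C@@](C)(O[Si](CC)(CC)CC)/C=C/C#C | intermediate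
8 | 4-chlorobut-2-yn-1-ol | OCC#CCCl | starting material
9 | tert-butyl[(4-chlorobut-2-yn-1-yl)oxy]dimethylsilane | ClCC#CCO[Si](C)(C)C(C)(C)C | intermediate
10 | 2-[(tert-butyldimethylsilyloxy)methyl]buta-2,3-dien-1-ol | OCC(CO[Si](C)(C)C(C)(C)C)=C=C | intermediate
11 | 2-[(tert-butyldimethylsilyloxy)methyl]buta-2,3-dienal | O=CC(CO[Si](C)(C)C(C)(C)C)=C=C | intermediate
12 | D-lactic acid, (R)-2-hydroxypropanoic acid | C[C@@H](O)C(=O)O | starting material
13 | pivalaldehyde (2,2-dimethylpropanal) | CC(C)(C)C=O | starting material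
14 | (2R,5R)-2-tert-butyl-5-methyl-1,3-dioxolan-4-one (cis) | C[C@H]1O[C@@H](C(C)(C)C)OC1=O | intermediate
15 | lithium (2R)-2-tert-butyl-5-methyl-1,3-dioxol-4-olate (lithium enolate of 14, not isolated) | CC1=C(O[Li])O[C@H](C(C)(C)C)O1 | intermediate
16 | lithium (1S)-1-[(2R,4S)-2-tert-butyl-4-methyl-5-oxo-1,3-dioxolan-4-yl]-2-[(tert-butyldimethylsilyloxy)methyl]buta-2,3-dien-1-olate (lithium aldolate, not isolated) | C[C@@]1([C@@H](O[Li])C(CO[Si](C)(C)C(C)(C)C)=C=C)O[C@@H](C(C)(C)C)OC1=O | intermediate
17 | (2R,5S)-2-tert-butyl-5-[(1S)-2-[(tert-butyldimethylsilyloxy)methyl]-1-(triethylsilyloxy)buta-2,3-dien-1-yl]-5-methyl-1,3-dioxolan-4-one | C[C@@]1([C@@H](O[Si](CC)(CC)CC)C(CO[Si](C)(C)C(C)(C)C)=C=C)O[C@@H](C(C)(C)C)OC1=O | intermediate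
18 | lithium acetylide of 7 (not isolated) | CC[C@H](C)[C@H](O[Si](CC)(CC)CC)[C@@](C)(O[Si](CC)(CC)CC)/C=C/C#C[Li] | intermediate
19 | (4S,5S,9E,11S,12S,13S)-3-[(tert-butyldimethylsilyloxy)methyl]-5-hydroxy-5,11,13-trimethyl-4,11,12-tris(triethylsilyloxy)pentadeca-1,2,9-trien-7-yn-6-one (ynone) | CC[C@H](C)[C@H](O[Si](CC)(CC)CC)[C@@](C)(O[Si](CC)(CC)CC)/C=C/C#CC(=O)[C@@](C)(O)[C@@H](O[Si](CC)(CC)CC)C(CO[Si](C)(C)C(C)(C)C)=C=C | intermediate
20 | (4S,5S,7Z,9E,11S,12S,13S)-8-(benzylamino)-3-[(tert-butyldimethylsilyloxy)methyl]-5-hydroxy-5,11,13-trimethyl-4,11,12-tris(triethylsilyloxy)pentadeca-1,2,7,9-tetraen-6-one (Z-enaminone, not isolated) | CC[C@H](C)[C@H](O[Si](CC)(CC)CC)[C@@](C)(O[Si](CC)(CC)CC)/C=C/C(NCc1ccccc1)=C/C(=O)[C@@](C)(O)[C@@H](O[Si](CC)(CC)CC)C(CO[Si](C)(C)C(C)(C)C)=C=C | intermediate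
21 | (3S,4S)-7-(benzylamino)-2-[(tert-butyldimethylsilyloxy)methyl]-7-[(1E,3S,4S,5S)-3,5-dimethyl-3,4-bis(triethylsilyloxy)hept-1-en-1-yl]-4-hydroxy-4-methyl-3-(triethylsilyloxy)bicyclo[4.2.0]oct-1-en-5-one (cyclobutane photoadduct, C6/C7 epimers, not isolated) | CC[C@H](C)[C@H](O[Si](CC)(CC)CC)[C@@](C)(O[Si](CC)(CC)CC)/C=C/C1(NCc2ccccc2)CC2=C(CO[Si](C)(C)C(C)(C)C)[C@H](O[Si](CC)(CC)CC)[C@](C)(O)C(=O)C12 | intermediate
22 | (5S,6S)-3-[(3E,5S,6S,7S)-2-(benzylamino)-5,7-dimethyl-5,6-bis(triethylsilyloxy)nona-1,3-dien-1-yl]-4-[(tert-butyldimethylsilyloxy)methyl]-6-hydroxy-6-methyl-5-(triethylsilyloxy)cyclohex-2-en-1-one (both C4 epimers, enamine geometry not fixed) | CC[C@H](C)[C@H](O[Si](CC)(CC)CC)[C@@](C)(O[Si](CC)(CC)CC)/C=C/C(NCc1ccccc1)=CC1=CC(=O)[C@@](C)(O)[C@@H](O[Si](CC)(CC)CC)C1CO[Si](C)(C)C(C)(C)C | intermediate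
23 | (5S,6S)-3-[(3E,5S,6S,7S)-2-(benzylamino)-5,6-dihydroxy-5,7-dimethylnona-1,3-dien-1-yl]-5,6-dihydroxy-4-(hydroxymethyl)-6-methylcyclohex-2-en-1-one (desilylated aminodienone, not isolated) | CC[C@H](C)[C@H](O)[C@@](C)(O)/C=C/C(NCc1ccccc1)=CC1=CC(=O)[C@@](C)(O)[C@@H](O)C1CO | intermediate
24 | (7S,8S,8aS)-3-[(1E,3S,4S,5S)-3,4-dihydroxy-3,5-dimethylhept-1-en-1-yl]-7,8-dihydroxy-7-methyl-1,7,8,8a-tetrahydro-6H-isochromen-6-one | CC[C@H](C)[C@H](O)[C@@](C)(O)/C=C/C1=CC2=CC(=O)[C@@](C)(O)[C@@H](O)[C@@H]2CO1 | target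

**Step count and risks**

Total steps: 13. Longest linear sequence: 8 (steps 1–5, then 11, 12 and 13).

Most likely to fail, first: step 12. It is the new step. Besides the wanted bonding of C5 to the central allene carbon, the excited dienaminone can lose energy by E/Z isomerisation of the C1′=C2′ olefin (re-equilibrated to the strongly favoured E isomer with a trace of I2 in daylight after step 13), close onto the proximal allene double bond, or lose benzylamine to a furanone through the free C7 hydroxyl if acid is present. The fallback uses known chemistry only and sets out from ynone 19. Heating 19 (toluene, 200 °C, microwave, BHT) lets the ynone alkyne and the distal allene double bond undergo the known thermal intramolecular allenyne [2+2] cycloaddition to the cyclobutene-fused dienone F1. Conjugate (aza-Michael) addition of benzylamine to this strained cyclobutenyl ketone gives the same amino cyclobutane 21, which opens by retro-Mannich fragmentation, so the route is rejoined at 22.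

Second: step 10. The C8 configuration rests on a closed chair transition state of a tetrasubstituted enolate, and both the enolate (above −70 °C) and the allenal are fragile. The fallback reverses the polarity of the C7–C8 bond formation and sets out from 14. Its enolate 15 is C-formylated (ethyl formate, −78 °C) to the quaternary aldehyde F2. The allenyl unit is then added by an indium Barbier reaction with chloride 9 (In, NaI, THF/H2O), where C8 is set by 1,2-induction from C7 (Cornforth-type attack anti to the ring C–O bond, on the methyl side), giving the carbinol F3. Silylation (Et3SiOSO2CF3, 2,6-lutidine) returns to the route at 17.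

Third: step 11. The carbonyl is flanked by a quaternary carbon, so addition may be slow, or the adduct may collapse early and take up a second acetylide. The fallback changes the acyl donor and sets out from 17. The dioxolanone is opened with Me(MeO)NMgCl (from Me(MeO)NH·HCl and iPrMgCl, THF, −20 °C) to the Weinreb amide F4 with loss of pivalaldehyde. Acetylide 18 (2.2 equiv, the first equivalent deprotonating the tertiary hydroxyl) then gives a stable chelated adduct that releases the ynone on work-up, rejoining the route at 19.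

Further compounds
F1 | step 12 | (3S,4S)-2-[(tert-butyldimethylsilyloxy)methyl]-7-[(1E,3S,4S,5S)-3,5-dimethyl-3,4-bis(triethylsilyloxy)hept-1-en-1-yl]-4-hydroxy-4-methyl-3-(triethylsilyloxy)bicyclo[4.2.0]octa-1,6-dien-5-one | CC[C@H](C)[C@H](O[Si](CC)(CC)CC)[C@@](C)(O[Si](CC)(CC)CC)/C=C/C1=C2C(=O)[C@@](C)(O)[C@@H](O[Si](CC)(CC)CC)C(CO[Si](C)(C)C(C)(C)C)=C2C1
F2 | step 10 | (2R,5S)-2-tert-butyl-5-formyl-5-methyl-1,3-dioxolan-4-one | C[C@@]1(C=O)O[C@@H](C(C)(C)C)OC1=O
F3 | step 10 | (2R,5S)-2-tert-butyl-5-[(1S)-2-[(tert-butyldimethylsilyloxy)methyl]-1-hydroxybuta-2,3-dien-1-yl]-5-methyl-1,3-dioxolan-4-one | C[C@@]1([C@@H](O)C(CO[Si](C)(C)C(C)(C)C)=C=C)O[C@@H](C(C)(C)C)OC1=O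
F4 | step 11 | (2S,3S)-4-[(tert-butyldimethylsilyloxy)methyl]-2-hydroxy-N-methoxy-N,2-dimethyl-3-(triethylsilyloxy)hexa-4,5-dienamide | CON(C)C(=O)[C@@](C)(O)[C@@H](O[Si](CC)(CC)CC)C(CO[Si](C)(C)C(C)(C)C)=C=C
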